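The plan rests on cutting the two exocyclic bonds on ring B (the dihydrofuran ring O1–C2–C3–C3a–C7a): C2–C1′ to the syringyl ring and C3–C9 to the hydroxymethyl carbon. The vicinal trans C2-aryl/C3-CH2OH pair is read as the result of adding aryl and carbon to opposite faces of the C2=C3 bond of a planar 7-methoxybenzofuran whose C2–H can be lithiated. In one operation a borate built from that C2-lithium compound and a syringyl pinacol boronate is allylated at C3 by a chiral allylpalladium cation as the syringyl group migrates from boron to C2 on the other face, which sets both stereocentres. The precursor is a 5-acetal-protected benzofuran-2-yllithium, a MOM-protected arylboronate and allyl acetate.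

Key step: step 6

Assumption: BINAP is used as the enantiomer that steers the allyl group to the C3 face drawn for 13.
Atom labels: benzofuran numbering (O1, C2, C3, C3a, C4–C7, C7a; ring A = benzo ring, ring B = furan ring); C1′ = ipso carbon of the syringyl ring (ring C); C9 = the carbon attached to C3.
Design remark: the aldehyde is carried as a dioxolane and the phenol as a MOM ether because both survive nBuLi, fluoride, ruthenium hydride and periodate and are removed together in one acidic operation; lithiation is held at –78 °C so that neither the acetal C–H nor ring A is metalated.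

Step 1
Reactants: 1 5-iodovanillin; 2 trimethylsilylacetylene
Product: 4 7-methoxy-2-(trimethylsilyl)-1-benzofuran-5-carbaldehyde, via ortho-(silylethynyl)phenol 3 (not isolated)
Conditions: PdCl2(PPh3)2 (2 mol %), CuI (4 mol %), Et3N, DMF, rt → 70 °C
Reagents that add atoms: none
Why: Sonogashira coupling at the aryl iodide is followed in the same pot by copper- and base-promoted 5-endo-dig cycloisomerisation of the ortho-alkynylphenol, a standard entry to 2-silylbenzofurans from ortho-iodophenols that forms no stereocentre.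

Step 2
Reactants: 4 7-methoxy-2-(trimethylsilyl)-1-benzofuran-5-carbaldehyde
Product: 5 7-methoxy-1-benzofuran-5-carbaldehyde
Conditions: TBAF (1.1 equiv), wet THF, 0 °C → rt
Reagents that add atoms: none
Why: Fluoride-induced protodesilylation, in which fluoride adds to silicon and the C2–Si bond of the heteroaryl silane is protonated by water, should free C2–H while leaving the aldehyde untouched.

Step 3
Reactants: 5 7-methoxy-1-benzofuran-5-carbaldehyde
Product: 6 2-(7-methoxy-1-benzofuran-5-yl)-1,3-dioxolane
Conditions: ethylene glycol, p-TsOH·H2O (catalytic), toluene, reflux (Dean–Stark)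
Reagents that add atoms: ethylene glycol, OCCO
Why: Acid-catalysed acetalisation with azeotropic removal of water masks the aldehyde against nBuLi and borohydride, and the catalytic acid loading should not harm the benzofuran.

Step 4
Reactants: 7 4-bromo-2,6-dimethoxyphenol
Product: 8 5-bromo-1,3-dimethoxy-2-(methoxymethoxy)benzene
Conditions: NaH, MOMCl, DMF, 0 °C → rt
Reagents that add atoms: chloromethyl methyl ether (MOMCl), COCCl
Why: Williamson-type O-alkylation of the sodium phenoxide should give the MOM ether, which tolerates organolithium, fluoride, ruthenium hydride and periodate and is cleaved later together with the acetal.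

Step 5
Reactants: 8 5-bromo-1,3-dimethoxy-2-(methoxymethoxy)benzene
Product: 9 2-[3,5-dimethoxy-4-(methoxymethoxy)phenyl]-4,4,5,5-tetramethyl-1,3,2-dioxaborolane
Conditions: B2pin2, PdCl2(dppf) (3 mol %), KOAc, 1,4-dioxane, 90 °C
Reagents that add atoms: bis(pinacolato)diboron (B2pin2), CC1(C)OB(OC1(C)C)B1OC(C)(C)C(C)(C)O1
Why: Miyaura borylation (oxidative addition, acetate-assisted transmetalation with the diboron reagent, reductive elimination) should convert the electron-rich aryl bromide into the pinacol boronate without touching the MOM ether.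

Step 6
Reactants: 6 2-(7-methoxy-1-benzofuran-5-yl)-1,3-dioxolane; 9 2-[3,5-dimethoxy-4-(methoxymethoxy)phenyl]-4,4,5,5-tetramethyl-1,3,2-dioxaborolane; 10 allyl acetate
Product: 13 (2S,3S)-3-allyl-2-[3,5-dimethoxy-4-(methoxymethoxy)phenyl]-5-(1,3-dioxolan-2-yl)-7-methoxy-2-(4,4,5,5-tetramethyl-1,3,2-dioxaborolan-2-yl)-2,3-dihydro-1-benzofuran, via benzofuran-2-yllithium 11 (not isolated), via lithium aryl(benzofuranyl)pinacolborate 12 (not isolated)
Conditions: nBuLi (1.05 equiv), THF, –78 °C; 9, –78 → 0 °C; then Pd2(dba)3 (2.5 mol %), the enantiomer of BINAP (6 mol %) that gives the (2S,3S) product, 10 (1.5 equiv), THF, 0 °C → rt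
Reagents that add atoms: none
Why: Proposed new method: nBuLi removes the acidic C2–H of 6, the lithium compound 11 adds to the vacant boron orbital of 9, and in the resulting borate 12 the C2=C3 enol ether is made strongly nucleophilic at C3 by the anionic boron; Pd2(dba)3 and BINAP ionise 10 to a cationic allylpalladium complex, C3 attacks one allyl terminus from the side away from the metal, and in concert the syringyl group moves from boron to C2 (1,2-metallate shift), which releases zerovalent palladium and lithium acetate. The closest known reaction type is the palladium-catalysed enantioselective allylation-triggered 1,2-boronate migration of indol-2-yl borates, a dearomative three-component coupling; its transfer from the indole enamine to the less nucleophilic benzofuran enol ether is the unproven part. No ring is closed: C3–C9 and C2–C1′ are formed on the existing ring B, which loses its aromaticity. The trans relation of aryl and allyl follows from the antiperiplanar course of the shift (the aryl group enters C2 on the face opposite to the incoming allyl group, boron stays on the allyl face), and the absolute configuration is set at C3 by the chiral bisphosphine on the allylpalladium cation, which selects one face of the flat borate. The step needs attack through C3 to outrun direct transfer of the aryl or benzofuranyl group from boron to palladium; this is secured by the coordinatively saturated boron of 12, which has no site for transmetalation, by the unhindered, electron-rich migrating group, and by C3 being the only carbon whose attack is coupled to the shift. Dioxolane, MOM ether and methyl ethers are inert to nBuLi at –78 °C and to the neutral catalytic conditions.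

Step 7
Reactants: 13 (2S,3S)-2-boryl-3-allyl-2-aryl-2,3-dihydrobenzofuran
Product: 14 (2S,3S)-3-allyl-2-[3,5-dimethoxy-4-(methoxymethoxy)phenyl]-5-(1,3-dioxolan-2-yl)-7-methoxy-2,3-dihydro-1-benzofuran
Conditions: TBAF·3H2O (3 equiv), toluene, 45 °C
Reagents that add atoms: none
Why: Fluoride-promoted protodeboronation of a tertiary benzylic pinacol boronate, in which the fluoroborate delivers a proton from bound water to the face that carried boron, should turn C2–B into C2–H with retention so that aryl and allyl stay trans.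

Step 8
Reactants: 14 (2S,3S)-3-allyl-2-aryl-2,3-dihydrobenzofuran
Product: 15 (2S,3S)-2-[3,5-dimethoxy-4-(methoxymethoxy)phenyl]-5-(1,3-dioxolan-2-yl)-7-methoxy-3-[(E)-prop-1-en-1-yl]-2,3-dihydro-1-benzofuran
Conditions: RuHCl(CO)(PPh3)3 (5 mol %), toluene, 80 °C
Reagents that add atoms: none
Why: Ruthenium hydride-catalysed olefin isomerisation (hydrometalation then β-hydride elimination) should move the terminal double bond one position to the internal propenyl isomer and stop there, because further migration would need insertion at the hindered tertiary C3, so neither stereocentre is touched.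

Step 9
Reactants: 15 (2S,3S)-3-[(E)-prop-1-enyl]-2-aryl-2,3-dihydrobenzofuran
Product: 18 [(2S,3R)-2-[3,5-dimethoxy-4-(methoxymethoxy)phenyl]-5-(1,3-dioxolan-2-yl)-7-methoxy-2,3-dihydro-1-benzofuran-3-yl]methanol, via vicinal diol 16 (not isolated), via 3-carbaldehyde 17 (not isolated)
Conditions: OsO4 (2 mol %), NaIO4 (4 equiv), 2,6-lutidine, dioxane/H2O (3:1), rt; extractive work-up, crude aldehyde used at once; NaBH4, MeOH, 0 °C
Reagents that add atoms: osmium tetroxide, O=[Os](=O)(=O)=O (delivers the oxygen); sodium periodate, [Na+].[O-]I(=O)(=O)=O (restores it)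
Why: Lemieux–Johnson oxidation (catalytic syn-dihydroxylation and periodate cleavage, buffered by 2,6-lutidine) should cut the propenyl group down to the C3 aldehyde, which is reduced at once by NaBH4 so that the epimerisable α-aryl aldehyde does not accumulate; C3 keeps its geometry and only its descriptor changes to R through the new priorities.

Step 10
Reactants: 18 protected (2S,3R)-hydroxymethyl dihydrobenzofuran
Product: 20 (2S,3R)-2-(4-hydroxy-3,5-dimethoxyphenyl)-3-(hydroxymethyl)-7-methoxy-2,3-dihydro-1-benzofuran-5-carbaldehyde, via MOM-protected aldehyde 19 (not isolated)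
Conditions: 2 M aq. HCl/THF (1:1), rt → 45 °C
Reagents that add atoms: water, O
Why: Acid-catalysed acetal hydrolysis should open the dioxolane first and then the phenolic MOM acetal in the same flask, and under these conditions any C2 epimer would return to the trans isomer by reversible ionisation of the para-hydroxybenzylic C2–O1 bond while C3 is unaffected.

Step 11
Reactants: 20 (2S,3R)-phenol aldehyde; 21 malonic acid
Product: 23 (E)-3-[(2S,3R)-2-(4-hydroxy-3,5-dimethoxyphenyl)-3-(hydroxymethyl)-7-methoxy-2,3-dihydro-1-benzofuran-5-yl]prop-2-enoic acid, via arylidenemalonic acid 22 (not isolated)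
Conditions: pyridine, piperidine (catalytic), 85 °C; then 1 M aq. HCl work-up
Reagents that add atoms: none
Why: Knoevenagel–Doebner condensation, in which amine-catalysed condensation of the aryl aldehyde with malonic acid is followed by decarboxylation in pyridine, should give the E-cinnamic acid under thermodynamic control, as in the preparation of sinapic acid from syringaldehyde, without affecting the free phenol, the primary alcohol or the stereocentres.

Compound list
1 | 5-iodovanillin (4-hydroxy-3-iodo-5-methoxybenzaldehyde) | COc1cc(C=O)cc(I)c1O | starting material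
2 | trimethylsilylacetylene | C#C[Si](C)(C)C | starting material
3 | 4-hydroxy-3-methoxy-5-[(trimethylsilyl)ethynyl]benzaldehyde (not isolated) | COc1cc(C=O)cc(C#C[Si](C)(C)C)c1O | intermediate
4 | 7-methoxy-2-(trimethylsilyl)-1-benzofuran-5-carbaldehyde | COc1cc(C=O)cc2cc([Si](C)(C)C)oc12 | intermediate
5 | 7-methoxy-1-benzofuran-5-carbaldehyde | COc1cc(C=O)cc2ccoc12 | intermediate
6 | 2-(7-methoxy-1-benzofuran-5-yl)-1,3-dioxolane | COc1cc(C2OCCO2)cc2ccoc12 | intermediate
7 | 4-bromo-2,6-dimethoxyphenol | COc1cc(Br)cc(OC)c1O | starting material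
8 | 5-bromo-1,3-dimethoxy-2-(methoxymethoxy)benzene | COCOc1c(OC)cc(Br)cc1OC | intermediate
9 | 2-[3,5-dimethoxy-4-(methoxymethoxy)phenyl]-4,4,5,5-tetramethyl-1,3,2-dioxaborolane | COCOc1c(OC)cc(B2OC(C)(C)C(C)(C)O2)cc1OC | intermediate
10 | allyl acetate | C=CCOC(C)=O | starting material
11 | [5-(1,3-dioxolan-2-yl)-7-methoxy-1-benzofuran-2-yl]lithium (not isolated) | [Li]c1cc2cc(C3OCCO3)cc(OC)c2o1 | intermediate
12 | lithium [3,5-dimethoxy-4-(methoxymethoxy)phenyl][5-(1,3-dioxolan-2-yl)-7-methoxy-1-benzofuran-2-yl](pinacolato)borate (not isolated) | [Li+].COCOc1c(OC)cc([B-]2(c3cc4cc(C5OCCO5)cc(OC)c4o3)OC(C)(C)C(C)(C)O2)cc1OC | intermediate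
13 | (2S,3S)-3-allyl-2-[3,5-dimethoxy-4-(methoxymethoxy)phenyl]-5-(1,3-dioxolan-2-yl)-7-methoxy-2-(4,4,5,5-tetramethyl-1,3,2-dioxaborolan-2-yl)-2,3-dihydro-1-benzofuran (aryl trans to allyl, boron cis to allyl) | COCOc1c(OC)cc([C@@]2(B3OC(C)(C)C(C)(C)O3)Oc3c(OC)cc(C4OCCO4)cc3[C@@H]2CC=C)cc1OC | intermediate
14 | (2S,3S)-3-allyl-2-[3,5-dimethoxy-4-(methoxymethoxy)phenyl]-5-(1,3-dioxolan-2-yl)-7-methoxy-2,3-dihydro-1-benzofuran (trans) | COCOc1c(OC)cc([C@H]2Oc3c(OC)cc(C4OCCO4)cc3[C@@H]2CC=C)cc1OC | intermediate
15 | (2S,3S)-2-[3,5-dimethoxy-4-(methoxymethoxy)phenyl]-5-(1,3-dioxolan-2-yl)-7-methoxy-3-[(E)-prop-1-en-1-yl]-2,3-dihydro-1-benzofuran (trans; any Z isomer converges in step 9) | COCOc1c(OC)cc([C@H]2Oc3c(OC)cc(C4OCCO4)cc3[C@@H]2/C=C/C)cc1OC | intermediate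
16 | 1-[(2S,3R)-2-aryl-5-(1,3-dioxolan-2-yl)-7-methoxy-2,3-dihydro-1-benzofuran-3-yl]propane-1,2-diol, aryl = 3,5-dimethoxy-4-(methoxymethoxy)phenyl, syn diol as a mixture of two diastereomers at the carbinol carbons, ring configuration as in 15 (not isolated) | COCOc1c(OC)cc([C@H]2Oc3c(OC)cc(C4OCCO4)cc3[C@@H]2C(O)C(C)O)cc1OC | intermediate
17 | (2S,3S)-2-[3,5-dimethoxy-4-(methoxymethoxy)phenyl]-5-(1,3-dioxolan-2-yl)-7-methoxy-2,3-dihydro-1-benzofuran-3-carbaldehyde (trans, not isolated) | COCOc1c(OC)cc([C@H]2Oc3c(OC)cc(C4OCCO4)cc3[C@@H]2C=O)cc1OC | intermediate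
18 | [(2S,3R)-2-[3,5-dimethoxy-4-(methoxymethoxy)phenyl]-5-(1,3-dioxolan-2-yl)-7-methoxy-2,3-dihydro-1-benzofuran-3-yl]methanol (trans) | COCOc1c(OC)cc([C@H]2Oc3c(OC)cc(C4OCCO4)cc3[C@@H]2CO)cc1OC | intermediate
19 | (2S,3R)-2-[3,5-dimethoxy-4-(methoxymethoxy)phenyl]-3-(hydroxymethyl)-7-methoxy-2,3-dihydro-1-benzofuran-5-carbaldehyde (not isolated) | COCOc1c(OC)cc([C@H]2Oc3c(OC)cc(C=O)cc3[C@@H]2CO)cc1OC | intermediate
20 | (2S,3R)-2-(4-hydroxy-3,5-dimethoxyphenyl)-3-(hydroxymethyl)-7-methoxy-2,3-dihydro-1-benzofuran-5-carbaldehyde | COc1cc([C@H]2Oc3c(OC)cc(C=O)cc3[C@@H]2CO)cc(OC)c1O | intermediate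
21 | malonic acid | OC(=O)CC(=O)O | starting material
22 | 2-{[(2S,3R)-2-(4-hydroxy-3,5-dimethoxyphenyl)-3-(hydroxymethyl)-7-methoxy-2,3-dihydro-1-benzofuran-5-yl]methylidene}propanedioic acid (not isolated) | COc1cc([C@H]2Oc3c(OC)cc(C=C(C(=O)O)C(=O)O)cc3[C@@H]2CO)cc(OC)c1O | intermediate
23 | (E)-3-[(2S,3R)-2-(4-hydroxy-3,5-dimethoxyphenyl)-3-(hydroxymethyl)-7-methoxy-2,3-dihydro-1-benzofuran-5-yl]prop-2-enoic acid | COc1cc([C@H]2Oc3c(OC)cc(/C=C/C(=O)O)cc3[C@@H]2CO)cc(OC)c1O | target

Total step count: 11. Longest linear sequence: 9 steps (steps 1, 2, 3, 6, 7, 8, 9, 10, 11); steps 4 and 5 make the boronate branch.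

Steps most likely to fail

1. Step 6 (the step proposed as a new method). What may go wrong: transfer of the aryl or benzofuranyl group from boron to the allylpalladium cation may outrun attack through C3, giving plain cross-coupling without the shift; the chiral ligand may discriminate poorly between the two C3 faces; nBuLi may metalate ring A in competition with C2. Fallback by known reactions, making the same two bonds stepwise and then resolving: setting out from 6 and 8, palladium-catalysed direct C2–H arylation (Pd(OAc)2, PCy3·HBF4, pivalic acid, K2CO3, DMA, 110 °C) should give the 2-arylbenzofuran F1; NBS (MeCN, 0 °C) should brominate the enol-ether carbon C3 to give the 3-bromobenzofuran F2; methoxycarbonylation (Pd(OAc)2, Xantphos, CO, MeOH, Et3N, 70 °C) should give the methyl benzofuran-3-carboxylate F3; Mg in MeOH/THF should reduce the C2=C3 bond, the methoxide formed settling the ester trans to the aryl group, to give the racemic trans dihydrobenzofuran ester F4; LiAlH4 (THF, 0 °C) should give the racemic alcohol F5, which is resolved by preparative HPLC on a chiral stationary phase, and the (2S,3R) enantiomer comes back to the route at 18.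

2. Step 7. What may go wrong: the C2–B bond may break through a free benzylic carbanion that is protonated from the face away from the allyl group, which erodes the trans relation at C2, or the fluoroborate may decompose by opening of ring B. Fallback by thermodynamic control of C2 in place of stereospecific protonolysis: setting out from 13, any protonolysis that cleaves the C–B bond (for example CsF, H2O, 1,4-dioxane, 60 °C) gives 14 mixed with its C2 epimer, the cis allyl compound F6; the mixture is treated with 2 M aq. HCl/THF at 45 °C, which removes acetal and MOM groups and, by reversible ionisation of the para-hydroxybenzylic C2–O1 bond, should convert the cis phenol aldehyde F7 into the trans phenol aldehyde F8 (C3 cannot epimerise at the allyl stage and steers the re-closure); re-acetalisation under the conditions of step 3 gives the phenol acetal F9, and MOM protection under the conditions of step 4 comes back to the route at 14.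

3. Step 8. What may go wrong: the ruthenium hydride may walk the double bond one position further, into conjugation with ring A, which would erase the C3 stereocentre, or it may stall on the hindered substrate. Fallback by one-carbon degradation through an aldehyde enol ether in place of olefin migration: setting out from 14, Lemieux–Johnson cleavage of the terminal alkene (OsO4 catalytic, NaIO4, 2,6-lutidine, dioxane/H2O) passes through the terminal diol F10 and gives the homologous aldehyde F11, in which C3 is β to the carbonyl and cannot epimerise; TBSOTf/Et3N (CH2Cl2, 0 °C) gives the silyl enol ether F12, the only enol ether this aldehyde can form; ozonolysis (one equivalent of O3, CH2Cl2/MeOH, –78 °C, then NaBH4) cleaves the electron-rich enol double bond to aldehyde 17 and reduces it in the same flask, coming back to the route at 18.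

Further compounds
F1 | step 6 | 2-{2-[3,5-dimethoxy-4-(methoxymethoxy)phenyl]-7-methoxy-1-benzofuran-5-yl}-1,3-dioxolane | COCOc1c(OC)cc(-c2cc3cc(C4OCCO4)cc(OC)c3o2)cc1OC
F2 | step 6 | 2-{3-bromo-2-[3,5-dimethoxy-4-(methoxymethoxy)phenyl]-7-methoxy-1-benzofuran-5-yl}-1,3-dioxolane | COCOc1c(OC)cc(-c2oc3c(OC)cc(C4OCCO4)cc3c2Br)cc1OC
F3 | step 6 | methyl 2-[3,5-dimethoxy-4-(methoxymethoxy)phenyl]-5-(1,3-dioxolan-2-yl)-7-methoxy-1-benzofuran-3-carboxylate | COCOc1c(OC)cc(-c2oc3c(OC)cc(C4OCCO4)cc3c2C(=O)OC)cc1OC
F4 | step 6 | racemic trans methyl 2-[3,5-dimethoxy-4-(methoxymethoxy)phenyl]-5-(1,3-dioxolan-2-yl)-7-methoxy-2,3-dihydro-1-benzofuran-3-carboxylate (2S,3S and 2R,3R) | COCOc1c(OC)cc([C@H]2Oc3c(OC)cc(C4OCCO4)cc3[C@@H]2C(=O)OC)cc1OC.COCOc1c(OC)cc([C@@H]2Oc3c(OC)cc(C4OCCO4)cc3[C@H]2C(=O)OC)cc1OC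
F5 | step 6 | racemic trans [2-[3,5-dimethoxy-4-(methoxymethoxy)phenyl]-5-(1,3-dioxolan-2-yl)-7-methoxy-2,3-dihydro-1-benzofuran-3-yl]methanol (2S,3R and 2R,3S; racemate of 18) | COCOc1c(OC)cc([C@H]2Oc3c(OC)cc(C4OCCO4)cc3[C@@H]2CO)cc1OC.COCOc1c(OC)cc([C@@H]2Oc3c(OC)cc(C4OCCO4)cc3[C@H]2CO)cc1OC
F6 | step 7 | (2R,3S)-3-allyl-2-[3,5-dimethoxy-4-(methoxymethoxy)phenyl]-5-(1,3-dioxolan-2-yl)-7-methoxy-2,3-dihydro-1-benzofuran (cis, C2 epimer of 14) | COCOc1c(OC)cc([C@@H]2Oc3c(OC)cc(C4OCCO4)cc3[C@@H]2CC=C)cc1OC
F7 | step 7 | (2R,3S)-3-allyl-2-(4-hydroxy-3,5-dimethoxyphenyl)-7-methoxy-2,3-dihydro-1-benzofuran-5-carbaldehyde (cis) | COc1cc([C@@H]2Oc3c(OC)cc(C=O)cc3[C@@H]2CC=C)cc(OC)c1O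
F8 | step 7 | (2S,3S)-3-allyl-2-(4-hydroxy-3,5-dimethoxyphenyl)-7-methoxy-2,3-dihydro-1-benzofuran-5-carbaldehyde (trans) | COc1cc([C@H]2Oc3c(OC)cc(C=O)cc3[C@@H]2CC=C)cc(OC)c1O
F9 | step 7 | 4-[(2S,3S)-3-allyl-5-(1,3-dioxolan-2-yl)-7-methoxy-2,3-dihydro-1-benzofuran-2-yl]-2,6-dimethoxyphenol (trans) | COc1cc([C@H]2Oc3c(OC)cc(C4OCCO4)cc3[C@@H]2CC=C)cc(OC)c1O
F10 | step 8 | 3-[(2S,3S)-2-[3,5-dimethoxy-4-(methoxymethoxy)phenyl]-5-(1,3-dioxolan-2-yl)-7-methoxy-2,3-dihydro-1-benzofuran-3-yl]propane-1,2-diol (mixture at the carbinol carbon) | COCOc1c(OC)cc([C@H]2Oc3c(OC)cc(C4OCCO4)cc3[C@@H]2CC(O)CO)cc1OC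
F11 | step 8 | 2-[(2S,3S)-2-[3,5-dimethoxy-4-(methoxymethoxy)phenyl]-5-(1,3-dioxolan-2-yl)-7-methoxy-2,3-dihydro-1-benzofuran-3-yl]acetaldehyde | COCOc1c(OC)cc([C@H]2Oc3c(OC)cc(C4OCCO4)cc3[C@@H]2CC=O)cc1OC
F12 | step 8 | tert-butyl{2-[(2S,3S)-2-[3,5-dimethoxy-4-(methoxymethoxy)phenyl]-5-(1,3-dioxolan-2-yl)-7-methoxy-2,3-dihydro-1-benzofuran-3-yl]ethenyloxy}dimethylsilane (E/Z mixture) | COCOc1c(OC)cc([C@H]2Oc3c(OC)cc(C4OCCO4)cc3[C@@H]2C=CO[Si](C)(C)C(C)(C)C)cc1OC
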